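Ring B is closed at the C5–C6 bond (labdane numbering) by an intramolecular vinylogous aldol condensation. The precursor is a ring A ketone, a 2,2,6-trimethylcyclohexanone whose quaternary C10 carries a 2-methylbut-3-enoyl group. Because C5 is flanked by the quaternary carbons C4 and C10 it cannot enolise, so the dienolate of the acyl chain is the only nucleophile and reaches C5 through its terminal carbon C6. One operation should give ring B with the C9 ketone next to C10; this ketone later enolises only toward C8, which fixes the C8=C9 olefin and the site of side-chain coupling. C10 is set by asymmetric allylation, C5 by hydrogenation anti to the C10 methyl.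

Key step: step 7

Numbering: ring A is C1–C5 plus C10, ring B is C5–C10; C17 is the methyl on C8, C20 the methyl on C10, C11–C16 the side chain.

Remark: (S)-3-methylpent-4-enoic acid is taken as a purchasable single enantiomer, and the (S)-ligand in step 2 is taken to give the (S)-ketone as in the parent 2-methylcyclohexanone series (otherwise the (R)-ligand is used).

**Step 1**
Reactants: 1 2,2,6-trimethylcyclohexan-1-one (racemic); 2 allyl chloroformate
Product: 3 allyl 2,6,6-trimethylcyclohex-1-en-1-yl carbonate
Conditions: LiN(SiMe3)2, THF, 0 °C; then 2, −78 °C → rt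
Reagents that add atoms: none
Why: Only C6–H of 1 is enolisable, and the hindered tetrasubstituted lithium enolate should be acylated on oxygen by the chloroformate (enolate O-acylation), which also erases the stereocentre of 1.

**Step 2**
Reactants: 3 allyl 2,6,6-trimethylcyclohex-1-en-1-yl carbonate
Product: 4 (2S)-2-allyl-2,6,6-trimethylcyclohexan-1-one
Conditions: Pd2(dba)3 (2.5 mol %), (S)-t-BuPHOX (6 mol %), THF, 25 °C
Reagents that add atoms: none
Why: Decarboxylative asymmetric Tsuji allylation: zerovalent palladium ionises the allyl carbonate, CO2 is lost, and the enolate recombines with the allyl unit inside the chiral phosphinooxazoline pocket, which sets the quaternary C10; enol carbonates of α-methylcyclohexanones are the established substrate class.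

**Step 3**
Reactants: 4 (2S)-2-allyl-2,6,6-trimethylcyclohexan-1-one
Product: 5 (6S)-2,2,6-trimethyl-6-[(E)-prop-1-enyl]cyclohexan-1-one
Conditions: PdCl2(MeCN)2 (10 mol %), toluene, 60 °C
Reagents that add atoms: none
Why: Palladium-catalysed olefin isomerisation should move the terminal double bond by one position to the more substituted internal olefin and stop there because C10 is quaternary; the olefin geometry is irrelevant for the next step.

**Step 4**
Reactants: 5 (6S)-2,2,6-trimethyl-6-[(E)-prop-1-enyl]cyclohexan-1-one
Product: 6 (1S)-1,3,3-trimethyl-2-oxocyclohexane-1-carbaldehyde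
Conditions: O3, CH2Cl2, −78 °C; then Me2S, −78 °C → rt
Reagents that add atoms: ozone, [O-][O+]=O
Why: Ozonolysis with reductive work-up cleaves the only olefin and leaves C9 as a formyl group on C10; the keto aldehyde has no α-hydrogen and is used without exposure to base.

**Step 5**
Reactants: 6 (1S)-1,3,3-trimethyl-2-oxocyclohexane-1-carbaldehyde; 7 crotyl bromide ((E)-1-bromobut-2-ene)
Product: 8 (6S)-6-(1-hydroxy-2-methylbut-3-enyl)-2,2,6-trimethylcyclohexan-1-one (mixture of diastereomers at the two new centres)
Conditions: Zn dust, THF/sat. aq NH4Cl, 0 °C → rt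
Reagents that add atoms: none
Why: Barbier crotylation: the allylzinc should add through its γ-carbon to the aldehyde, which is far more reactive than the doubly neopentyl ketone, and the buffered protic medium prevents retro-aldol cleavage; the two new stereocentres are not controlled because both carbons become sp2 later.

**Step 6**
Reactants: 8 (6S)-6-(1-hydroxy-2-methylbut-3-enyl)-2,2,6-trimethylcyclohexan-1-one
Product: 9 (6S)-2,2,6-trimethyl-6-(2-methylbut-3-enoyl)cyclohexan-1-one (epimers at the methyl-bearing carbon)
Conditions: Dess–Martin periodinane, CH2Cl2, 0 °C → rt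
Reagents that add atoms: none
Why: Dess–Martin oxidation converts the secondary alcohol into the C9 ketone without base; partial drift of the olefin into conjugation would be harmless because both isomers give the same dienolate.

**Step 7**
Reactants: 9 (6S)-2,2,6-trimethyl-6-(2-methylbut-3-enoyl)cyclohexan-1-one
Product: 12 (8aR)-2,5,5,8a-tetramethyl-6,7,8,8a-tetrahydronaphthalen-1(5H)-one, via potassium dienolate 10 (not isolated), via tertiary aldol 11 (not isolated)
Conditions: KOt-Bu (1.1 equiv), t-BuOH/THF, 25 → 80 °C
Reagents that add atoms: none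
Why: tert-Butoxide removes the doubly activated C8–H to give the linear dienolate 10, whose terminal carbon C6 adds to the C5 carbonyl of ring A, and the tertiary aldol 11 then loses water by vinylogous E1cB elimination across C5–C6 to give the conjugated dienone 12; the closest known reaction type is the intramolecular vinylogous aldol condensation, the dienolate counterpart of the aldol closure in a Robinson annulation. Ring B closes in the 6-exo-trig mode at the C5 carbonyl, with both double bonds of the dienolate inside the forming ring. No stereocentre from this step is kept, since the C5 carbinol is destroyed on dehydration; C10 is quaternary and cannot epimerise, and C5 is set in step 8. The step needs γ- over α-attack, secured because α-attack would give a four-membered ring, and it needs a single enolisable site, secured because the ring A ketone lies between the quaternary carbons C4 and C10. The main competitor, retro-Claisen cleavage of the non-enolisable 1,3-diketone, should be held back by the bulky alkoxide and by fast conversion of the C9 carbonyl into its dienolate, while dehydration, possible only toward C6, makes the closure irreversible.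

**Step 8**
Reactants: 12 (8aR)-2,5,5,8a-tetramethyl-6,7,8,8a-tetrahydronaphthalen-1(5H)-one
Product: 13 (4aR,8aR)-2,5,5,8a-tetramethyloctahydronaphthalen-1(2H)-one (epimers at C2 of the ring, labdane C8)
Conditions: H2 (1–4 atm), 10% Pd/C, EtOAc, rt
Reagents that add atoms: none
Why: Heterogeneous hydrogenation should saturate both olefins and deliver hydrogen to C5 from the face opposite the axial C10 methyl and the axial C4 methyl, giving the trans ring fusion (5R), as in the hydrogenation of steroidal 5-enes; the C8 epimers are carried on because C8 becomes sp2 in step 9.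

**Step 9**
Reactants: 13 (4aR,8aR)-2,5,5,8a-tetramethyloctahydronaphthalen-1(2H)-one
Product: 14 (4aR,8aR)-2,5,5,8a-tetramethyl-3,4,4a,5,6,7,8,8a-octahydronaphthalen-1-yl trifluoromethanesulfonate
Conditions: LiN(i-Pr)2, THF, −78 → 0 °C; then PhNTf2, 0 °C → rt
Reagents that add atoms: N-phenyl-bis(trifluoromethanesulfonimide), O=S(=O)(N(c1ccccc1)S(=O)(=O)C(F)(F)F)C(F)(F)F
Why: The C9 ketone can enolise only toward C8 because C10 is quaternary, so O-triflation of the enolate should give a single enol triflate and fix the tetrasubstituted C8=C9 olefin.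

**Step 10**
Reactants: 15 (R)-3-(benzyloxy)propane-1,2-diol
Product: 16 (S)-3-(benzyloxy)-2-hydroxypropyl acetate
Conditions: AcCl (1.05 equiv), 2,4,6-collidine, CH2Cl2, −78 °C
Reagents that add atoms: acetyl chloride, CC(=O)Cl
Why: Acetyl chloride with a hindered pyridine base at low temperature acylates the primary hydroxyl selectively over the secondary one (selective primary acylation); the stereocentre is not touched.

**Step 11**
Reactants: 16 (S)-3-(benzyloxy)-2-hydroxypropyl acetate; 17 (S)-3-methylpent-4-enoic acid
Product: 18 (2S)-1-acetoxy-3-(benzyloxy)propan-2-yl (3S)-3-methylpent-4-enoate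
Conditions: DCC, DMAP (cat.), CH2Cl2, 0 °C → rt
Reagents that add atoms: none
Why: Steglich esterification acylates the secondary hydroxyl quickly enough to outrun acetyl migration, and the acid cannot epimerise because its stereocentre is β to the carboxyl.

**Step 12**
Reactants: 18 (2S)-1-acetoxy-3-(benzyloxy)propan-2-yl (3S)-3-methylpent-4-enoate; 19 9-borabicyclo[3.3.1]nonane (9-BBN); 14 (4aR,8aR)-2,5,5,8a-tetramethyl-3,4,4a,5,6,7,8,8a-octahydronaphthalen-1-yl trifluoromethanesulfonate
Product: 21 (2S)-1-acetoxy-3-(benzyloxy)propan-2-yl (3R)-3-methyl-5-[(4aR,8aR)-2,5,5,8a-tetramethyl-3,4,4a,5,6,7,8,8a-octahydronaphthalen-1-yl]pentanoate, via B-alkyl-9-BBN adduct 20 (not isolated)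
Conditions: 18, 19, THF, 0 °C → rt; then 14, Pd(dppf)Cl2 (10 mol %), AsPh3, Cs2CO3, DMF/THF/H2O, rt → 45 °C
Reagents that add atoms: none
Why: Anti-Markovnikov hydroboration of the terminal olefin followed by B-alkyl Suzuki–Miyaura coupling with the enol triflate forms the C9–C11 bond; 2,6,6-trisubstituted cyclohexenyl triflates are known partners in this coupling, and the carbonate base at mild temperature should spare the acetate and the esters.

**Step 13**
Reactants: 21 (2S)-1-acetoxy-3-(benzyloxy)propan-2-yl (3R)-3-methyl-5-[(4aR,8aR)-2,5,5,8a-tetramethyl-3,4,4a,5,6,7,8,8a-octahydronaphthalen-1-yl]pentanoate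
Product: 22 (2S)-1-acetoxy-3-hydroxypropan-2-yl (3R)-3-methyl-5-[(4aR,8aR)-2,5,5,8a-tetramethyl-3,4,4a,5,6,7,8,8a-octahydronaphthalen-1-yl]pentanoate (CNP0216082.1)
Conditions: H2 (1 atm), 10% Pd/C, EtOAc, rt
Reagents that add atoms: none
Why: Hydrogenolysis of the benzyl ether under neutral conditions should free the primary hydroxyl without acyl migration, and the tetrasubstituted C8=C9 olefin is expected to be inert to Pd/C at this pressure.

**Compound list**
1 | 2,2,6-trimethylcyclohexan-1-one (racemic) | CC1CCCC(C)(C)C1=O | starting material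
2 | allyl chloroformate | C=CCOC(=O)Cl | starting material
3 | allyl 2,6,6-trimethylcyclohex-1-en-1-yl carbonate | C=CCOC(=O)OC1=C(C)CCCC1(C)C | intermediate
4 | (2S)-2-allyl-2,6,6-trimethylcyclohexan-1-one | C=CC[C@]1(C)CCCC(C)(C)C1=O | intermediate
5 | (6S)-2,2,6-trimethyl-6-[(E)-prop-1-enyl]cyclohexan-1-one | C/C=C/[C@]1(C)CCCC(C)(C)C1=O | intermediate
6 | (1S)-1,3,3-trimethyl-2-oxocyclohexane-1-carbaldehyde | O=C[C@]1(C)CCCC(C)(C)C1=O | intermediate
7 | crotyl bromide, (E)-1-bromobut-2-ene | C/C=C/CBr | starting material
8 | (6S)-6-(1-hydroxy-2-methylbut-3-enyl)-2,2,6-trimethylcyclohexan-1-one, diastereomer mixture | C=CC(C)C(O)[C@]1(C)CCCC(C)(C)C1=O | intermediate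
9 | (6S)-2,2,6-trimethyl-6-(2-methylbut-3-enoyl)cyclohexan-1-one, epimer mixture | C=CC(C)C(=O)[C@]1(C)CCCC(C)(C)C1=O | intermediate
10 | potassium 2-methyl-1-[(1S)-1,3,3-trimethyl-2-oxocyclohexyl]buta-1,3-dien-1-olate | C=CC(C)=C([O-])[C@]1(C)CCCC(C)(C)C1=O.[K+] | intermediate
11 | (8aR)-4a-hydroxy-2,5,5,8a-tetramethyl-4a,5,6,7,8,8a-hexahydronaphthalen-1(4H)-one, configuration at C4a open | CC1=CCC2(O)C(C)(C)CCC[C@@]2(C)C1=O | intermediate
12 | (8aR)-2,5,5,8a-tetramethyl-6,7,8,8a-tetrahydronaphthalen-1(5H)-one | CC1=CC=C2C(C)(C)CCC[C@@]2(C)C1=O | intermediate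
13 | (4aR,8aR)-2,5,5,8a-tetramethyloctahydronaphthalen-1(2H)-one, C2 epimers | CC1CC[C@@H]2C(C)(C)CCC[C@@]2(C)C1=O | intermediate
14 | (4aR,8aR)-2,5,5,8a-tetramethyl-3,4,4a,5,6,7,8,8a-octahydronaphthalen-1-yl trifluoromethanesulfonate | FC(F)(F)S(=O)(=O)OC1=C(C)CC[C@@H]2C(C)(C)CCC[C@@]12C | intermediate
15 | (R)-3-(benzyloxy)propane-1,2-diol | OC[C@@H](O)COCc1ccccc1 | starting material
16 | (S)-3-(benzyloxy)-2-hydroxypropyl acetate | CC(=O)OC[C@@H](O)COCc1ccccc1 | intermediate
17 | (S)-3-methylpent-4-enoic acid | OC(=O)C[C@H](C)C=C | starting material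
18 | (2S)-1-acetoxy-3-(benzyloxy)propan-2-yl (3S)-3-methylpent-4-enoate | CC(=O)OC[C@H](COCc1ccccc1)OC(=O)C[C@H](C)C=C | intermediate
19 | 9-borabicyclo[3.3.1]nonane (9-BBN) | C1CC2CCCC(C1)B2 | starting material
20 | (2S)-1-acetoxy-3-(benzyloxy)propan-2-yl (3R)-5-(9-borabicyclo[3.3.1]nonan-9-yl)-3-methylpentanoate | CC(=O)OC[C@H](COCc1ccccc1)OC(=O)C[C@H](C)CCB1C2CCCC1CCC2 | intermediate
21 | (2S)-1-acetoxy-3-(benzyloxy)propan-2-yl (3R)-3-methyl-5-[(4aR,8aR)-2,5,5,8a-tetramethyl-3,4,4a,5,6,7,8,8a-octahydronaphthalen-1-yl]pentanoate | CC(=O)OC[C@H](COCc1ccccc1)OC(=O)C[C@H](C)CCC1=C(C)CC[C@@H]2C(C)(C)CCC[C@@]12C | intermediate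
22 | (2S)-1-acetoxy-3-hydroxypropan-2-yl (3R)-3-methyl-5-[(4aR,8aR)-2,5,5,8a-tetramethyl-3,4,4a,5,6,7,8,8a-octahydronaphthalen-1-yl]pentanoate | CC(=O)OC[C@H](CO)OC(=O)C[C@H](C)CCC1=C(C)CC[C@@H]2C(C)(C)CCC[C@@]12C | target

Total step count: 13. Longest linear sequence: 11 (steps 1–9, 12, 13).

**Steps most likely to fail**

Step 7. Alkoxide or the hydroxide released on dehydration may cleave the non-enolisable 1,3-diketone by retro-Claisen fragmentation, or the addition to the hindered C5 carbonyl may revert faster than water is lost. The fallback sets out from 9 and comes back at 12; it preforms the nucleophile and activates the electrophile instead of relying on a reversible base-mediated condensation. Compound 9 is silylated (TBSOTf, Et3N, CH2Cl2, 0 °C) to the silyl dienol ether (6S)-6-{1-[(tert-butyldimethylsilyl)oxy]-2-methylbuta-1,3-dienyl}-2,2,6-trimethylcyclohexan-1-one F1. Treatment with TiCl4 (CH2Cl2, −78 °C) should bring about an intramolecular vinylogous Mukaiyama aldol addition through C6 to give the tertiary aldol 11, isolated in this variant. Dehydration with Burgess reagent (or SOCl2/pyridine) then gives 12.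

Step 12. Oxidative addition to the triflate, which lies between the quaternary C10 and the methyl-bearing C8, may be too slow at temperatures the acetate tolerates, and the aqueous base may start acetate hydrolysis and acyl migration. The fallback sets out from 17 and 14 and comes back at 21; it attaches the glyceride after the coupling. Acid 17 is esterified (MeOH, cat. H2SO4) to methyl (S)-3-methylpent-4-enoate F3. Hydroboration with 9-BBN gives methyl (3R)-5-(9-borabicyclo[3.3.1]nonan-9-yl)-3-methylpentanoate F4, which is coupled with 14 under more forcing conditions (Pd(dppf)Cl2, K3PO4, DMF, 80 °C) to methyl (3R)-3-methyl-5-[(4aR,8aR)-2,5,5,8a-tetramethyl-3,4,4a,5,6,7,8,8a-octahydronaphthalen-1-yl]pentanoate F5. Saponification (LiOH, THF/H2O) gives (3R)-3-methyl-5-[(4aR,8aR)-2,5,5,8a-tetramethyl-3,4,4a,5,6,7,8,8a-octahydronaphthalen-1-yl]pentanoic acid F6, and Steglich esterification of F6 with 16 (DCC, DMAP, CH2Cl2) gives 21.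

Step 8. Hydrogen may be delivered to C5 with poor facial selectivity, or the shielded C5=C6 olefin may resist saturation after the enone olefin has been reduced. The fallback sets out from 12 and comes back at 13; it installs the C5 hydrogen by dissolving-metal reduction. Compound 12 is treated with Li in NH3/THF with t-BuOH at −78 °C; 1,6-reduction should protonate the δ-carbon C5 axially, anti to the C10 methyl, and give after work-up the trans-fused enone (4aR,8aR)-2,5,5,8a-tetramethyl-4a,5,6,7,8,8a-hexahydronaphthalen-1(4H)-one F2 (its deconjugated isomer behaves alike). Hydrogenation of the remaining unhindered olefin (H2, Pd/C, EtOAc) gives 13.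

**Further compounds**
F1 | step 7 | (6S)-6-{1-[(tert-butyldimethylsilyl)oxy]-2-methylbuta-1,3-dienyl}-2,2,6-trimethylcyclohexan-1-one | C=CC(C)=C(O[Si](C)(C)C(C)(C)C)[C@]1(C)CCCC(C)(C)C1=O
F2 | step 8 | (4aR,8aR)-2,5,5,8a-tetramethyl-4a,5,6,7,8,8a-hexahydronaphthalen-1(4H)-one | CC1=CC[C@@H]2C(C)(C)CCC[C@@]2(C)C1=O
F3 | step 12 | methyl (S)-3-methylpent-4-enoate | COC(=O)C[C@H](C)C=C
F4 | step 12 | methyl (3R)-5-(9-borabicyclo[3.3.1]nonan-9-yl)-3-methylpentanoate | COC(=O)C[C@H](C)CCB1C2CCCC1CCC2
F5 | step 12 | methyl (3R)-3-methyl-5-[(4aR,8aR)-2,5,5,8a-tetramethyl-3,4,4a,5,6,7,8,8a-octahydronaphthalen-1-yl]pentanoate | COC(=O)C[C@H](C)CCC1=C(C)CC[C@@H]2C(C)(C)CCC[C@@]12C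
F6 | step 12 | (3R)-3-methyl-5-[(4aR,8aR)-2,5,5,8a-tetramethyl-3,4,4a,5,6,7,8,8a-octahydronaphthalen-1-yl]pentanoic acid | OC(=O)C[C@H](C)CCC1=C(C)CC[C@@H]2C(C)(C)CCC[C@@]12C
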